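If target charged at the start does not touch the making of target, Friday's flask is Monday's flask with an extra pool in it, and two chemists dispute what that pool does.

| flask | starting material | partner | target | time |
|---|---|---|---|---|
| Monday's | 0.200 M | 0.160 M |  |  |
| Tuesday's | 0.0800 M | 0.0400 M |  |  |
| Wednesday's | 0.200 M | 0.240 M |  |  |
| Sunday's | 0.300 M | 0.160 M |  |  |
| Friday's | 0.200 M | 0.160 M | 0.100 M | 49 min |

- Monday's run (time / min: [target] / M): 2.2: 0.0108; 6.6: 0.0278; 13: 0.0465; 20: 0.0616; 29: 0.0757; 38: 0.0826; 49: 0.0887
- Tuesday's run (time / min: [target] / M): 2.2: 0.0018; 6.6: 0.0036; 13: 0.0065; 20: 0.0098; 29: 0.0121; 38: 0.0159; 49: 0.0189
- Wednesday's run (time / min: [target] / M): 2.2: 0.0152; 6.6: 0.0404; 13: 0.0668; 20: 0.0874; 29: 0.1059; 38: 0.1145; 49: 0.1209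
- Sunday's run (time / min: [target] / M): 2.2: 0.0130; 6.6: 0.0341; 13: 0.0564; 20: 0.0735; 29: 0.0881; 38: 0.0957; 49: 0.1009

(standard deviation of a reading: 6 × 10⁻⁴ M)

- apparent order in [starting material] of the starting rate, round the charge of the Monday's run (the rate where two percent of its starting material have turned into target) (one fixed amount of target, the same in the runs compared)
- apparent order in [partner] of the starting rate, round the charge of the Monday's run (the rate where two percent of its starting material have turned into target)
- target in the Friday's run at 49 min, as a share of the starting material charged

- Overall: starting material + partner -> target.
- Constant volume, constant temperature.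
- The analysis sees a species whether free or bound.
- "The second partner" is partner.
- An order is taken over about fifteen percent of the charge, up and down.
- A share of target counts the target that was charged too.

The first chemist writes the balance of the partner, the limiting reagent of Monday's charge (0.160 M against 0.200 M of starting material). Each target made costs one partner and charged target cost none, so Friday starts with Monday's c(partner) and c(starting material). On this bystander view Friday holds the charge plus Monday's last reading, 0.189 M, which is 94.3 % of the starting material.

The second chemist made the forecast: 0.55 and 0.9 for the orders, and 82 % for Friday, between 68 % and 91 %. Her ground: “With target already charged, Friday should run slower”.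

My own reckoning differs from both, and it starts from the same balance. Monday's first reading gives an early constant of 0.153 M⁻¹ min⁻¹, taken as the rate over the product of the charges. Over Monday's last interval c(target) averages 0.0857 M. The balance then leaves enough partner and starting material for a making rate of 0.00130 M min⁻¹, but the slope read is 5.55 × 10⁻⁴ M min⁻¹. If target leaves by a first-order drain, the difference over c(target) is a drain constant of 0.00875 min⁻¹, a time constant of 114 min. This is a rough reading, since the early constant is held fixed.

The quantity to carry is the survival share, the fraction of a target pool still standing after a time t, exp(-t/τ). At 49 min it is 65.1 %. Friday is then Monday's last reading plus that share of the charge, 76.9 %, lower than the forecast and reached on another ground: a drain, where the forecast has slower running.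

The simulation gives 0.58 and 1.0 for the orders and 79.1 % for Friday, each inside the forecast's range, and Friday falls short of the bystander's sum.

    starting material + partner → target + by-product (0.7020 M⁻¹ min⁻¹)
    2 starting material ⇌ idle substrate dimer, settled at all times (41.80 M⁻¹)
    target → decomposed product (0.007260 min⁻¹)

Friday is held down by the conversion of target into decomposed product. The run without that step gives 105 % against 79.1 %, above the forecast's high end, so that change would make the forecast wrong. There the survival share is 100%, the charge stands whole, and the new target is 0.110 M. In the real Friday, taking off Monday's last reading leaves a share of 69.6 %, against the survival share of 65.1 % read from Monday's run. The bystander's sum is right where the survival share is close to one: at 2.2 min, the time of Monday's first reading, exp(-k2·t) with the constant of the last step gives 98.4 %.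

The numbers in the tables were computed for substances that don't exist; noise was put on by code.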